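All runs were generated by integration for substances that don't exist; the scatter is artificial.

A leftover of coupling partner is what I reckon first for this flask. At one partner per substrate, the 0.900 equiv charged leaves 10.0% of the substrate over, and the last reading, 10% at 120 s, already stands there after 16% at 80.0 s, each with a scatter of 2 percentage points. So I doubt one to one.

- gamma: substrate 0.80 M; coupling partner 0.90 equiv; scavenger 0.50 equiv; the very flask that is asked about, followed so far
- flask: substrate 0.80 M; coupling partner 0.900 equiv; scavenger 0.500 equiv; time 6.0 min

- gamma (time / s: substrate / %, target / %): 10.0: 60, 6; 12.0: 55, 5; 20.0: 42, 6; 30.0: 33, 14; 50.0: 20, 22; 80.0: 16, 18; 120: 10, 24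

(standard deviation of a reading: 2 percentage points)

- part of the substrate that has reacted at 6.0 min
- share of the unused coupling partner that is free and not bound as idle adduct, at 6.0 min

At that last reading, target is 26.7% of the substrate reacted. The rest is unseen, and I assume it goes two substrates per partner. Each target then costs one partner and each unseen substrate 0.5, which gives 0.633. This is the partner cost: coupling partner spent per substrate reacted. The charge then pays for 1.42 of substrate, more than the one equivalent present, so I take substrate as the limiting reagent, with 29.6% of the partner charge over at full conversion.

Running the readings on as a second-order decay from the last one, I get 96.4% reacted at 6.0 min. If the scavenger takes one equivalent per target and also takes whatever binds the partner, its 0.500 equiv exceeds the target share, so my guess for the free share is close to 100 percent, though the runs cannot show it. The forecast says 95% and 40%, the second lower than my free share, holding that “active reagent is being lost”.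

This flask gives 98.3% reacted and a free share of >99.9%, with 27% of the partner charge left at 6.0 min against the 29.6% I reckoned for full conversion.

    substrate + coupling partner ⇌ intermediate (K = 1.20 /M, k = 0.0860 /M/s)
    scavenger + released group → scavenged by-product (k = 2.60 /M/s)
    substrate + intermediate → side product (k = 0.160 /M/s)
    coupling partner + released group ⇌ idle adduct, settled at all times (K = 1.90 /M)
    intermediate ⇌ target + released group (K = 1.10 M, k = 0.0410 /s)
    target → over-reaction product (k = 9.00 × 10⁻⁵ /s)

The side product holds two substrates, and its percentages count both. The neighbour flask, charged with 0.230 equiv of coupling partner and otherwise alike, pays at the same cost for 0.363 equivalents of substrate. That flask reaches 39.2% reacted at 6.0 min, with its partner down to 0.0096% of its charge, so there the partner is first to run out. At that time it holds 6.56% target and 32.5% side product, and 60.8% of its substrate is still unreacted.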